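## Retrosynthetic overview

1. Numbering: C1 = carboxyl carbon, C3 and C6 = dioxane carbons, C10≡C11–C12=C13 = enyne, C22 = terminal CH2. Acid 20 comes from primary alcohol 18 by oxidation at C1.
2. The 1,2-dioxane is the only ring of the target and is closed last. It is cut at O–C3: the C6 hydroperoxy ketal opens a temporary four-membered ring, an (R)-oxetane spanning C1–C3 that is made first from an epoxide, with inversion. C6 then follows by anomeric equilibration.
3. C6–C7 is cut to a Weinreb amide (C1–C6) and a Grignard reagent (C7–C22). C9–C10 is cut to a terminal enyne and 1,3-dibromopropane.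
4. Key disconnection C13–C14. The enabling feature is the conjugated E-enyne: four contiguous unsaturated carbons C10–C13, each bearing at most one hydrogen. They map onto C3, C4, C5 and C6 of a pyridazine ring whose N1=N2 unit can leave as N2.
5. Non-8-enylmagnesium bromide adds to C6 of pyridazine 1-oxide. Dearomatisation, electrocyclic opening of the six-membered ring and loss of N2 deliver the bond, the E-alkene and the alkyne in one operation.

Key step: step 3

Remark: the carbon numbering of the target (C1–C22) is used for all intermediates. Compounds 1, 3, 8 and 11 are taken as commercial.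

## Route

Step 1
Reactants: 1 pyridazine
Product: 2 pyridazine 1-oxide
Conditions: mCPBA (1.05 equiv), CH2Cl2, 0 °C → rt
Reagents that add atoms: mCPBA, O=C(OO)c1cccc(Cl)c1
Why: Peracid N-oxidation of an azine; the two nitrogens of 1 are equivalent, so only one mono-N-oxide can form, and the first oxidation deactivates the ring toward a second.

Step 2
Reactants: 3 9-bromonon-1-ene
Product: 4 non-8-en-1-ylmagnesium bromide (THF solution, titrated and used directly)
Conditions: Mg turnings, cat. 1,2-dibromoethane, THF, rt → 40 °C
Reagents that add atoms: magnesium, [Mg]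
Why: Standard Grignard formation from a primary alkyl bromide; the terminal alkene is too remote to cyclise onto the radical or carbanion centre.

Step 3
Reactants: 2 pyridazine 1-oxide; 4 non-8-en-1-ylmagnesium bromide
Product: 7 (3E)-trideca-3,12-dien-1-yne, via dihydropyridazine adduct 5 (not isolated), via dienyl diazotate 6 (not isolated)
Conditions: 4 (1.1 equiv) added dropwise to 2, THF, −78 °C; then warm to rt (N2 evolution); aq NH4Cl
Reagents that add atoms: none
Why: The Grignard reagent, held by Mg–O coordination to the N-oxide oxygen, adds to ring carbon C6 next to N1, which dearomatises 2 to the 1,6-dihydropyridazine 5 and makes the C13–C14 bond of the target. On warming, 5 opens by a thermal disrotatory 6π electrocyclic reaction (N1–C6 cleavage) to the dienyl diazotate 6, and anti elimination of N2 and HOMgBr across the former ring C3=C4 bond turns that cis double bond into the terminal alkyne. The closest known reaction types are the opening of pyridazine N-oxides by Grignard reagents to but-1-en-3-ynes and the opening of pyridine N-oxides to (2Z,4E)-dienal oximes. No ring is closed and no stereocentre is formed; the only stereochemical element, the E double bond, should be set by outward rotation of the alkyl group at the sp3 carbon of 5 during ring opening. The step needs regioselectivity for ring C6 over C3, C4 and C5, which the N-oxide secures by activation and chelation, and it needs mono-addition, which slow addition at −78 °C secures because no Grignard reagent is left when 6 forms. The isolated terminal alkene of 4 is inert under these conditions.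

Step 4
Reactants: 7 (3E)-trideca-3,12-dien-1-yne; 8 1,3-dibromopropane
Product: 10 (10E)-16-bromohexadeca-1,10-dien-12-yne, via lithium acetylide 9 (not isolated)
Conditions: n-BuLi, THF, −78 °C; then DMPU, 8 (4 equiv), −78 °C → rt
Reagents that add atoms: none
Why: SN2 alkylation of a lithium acetylide in THF/DMPU; the excess of the symmetrical dihalide suppresses double alkylation, and the E-alkene is not touched.

Step 5
Reactants: 11 (R)-2-(but-3-en-1-yl)oxirane [(R)-1,2-epoxy-5-hexene]
Product: 12 (R)-2-(but-3-en-1-yl)oxetane
Conditions: Me3S(O)I (2.5 equiv), KOt-Bu (2.5 equiv), t-BuOH, 50 °C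
Reagents that add atoms: trimethylsulfoxonium iodide, C[S+](C)(C)=O.[I-]
Why: Corey–Chaykovsky-type ring expansion; the sulfoxonium ylide opens the epoxide at its CH2 terminus and the alkoxide then displaces DMSO (4-exo-tet), so the C3–O bond is never broken and the R configuration at C3 is retained.

Step 6
Reactants: 12 (R)-2-(but-3-en-1-yl)oxetane
Product: 13 methyl 3-[(2R)-oxetan-2-yl]propanoate
Conditions: O3, NaOH (2.5 M in MeOH), CH2Cl2, −78 °C
Reagents that add atoms: ozone, [O-][O+]=O; methanol, CO
Why: Oxidative ozonolysis in methanolic NaOH funnels both the carbonyl oxide (methoxy hydroperoxide dehydration) and the aldehyde (hemiacetal oxidation) to the methyl ester; the oxetane is inert to base and far less reactive toward ozone than the alkene.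

Step 7
Reactants: 13 methyl 3-[(2R)-oxetan-2-yl]propanoate
Product: 14 N-methoxy-N-methyl-3-[(2R)-oxetan-2-yl]propanamide
Conditions: MeONHMe·HCl (1.5 equiv), i-PrMgCl (3 equiv), THF, −20 → 0 °C
Reagents that add atoms: N,O-dimethylhydroxylamine hydrochloride, CNOC.Cl
Why: Weinreb amide formation by aminolysis of the ester with the magnesium amide; the amide is a far better nucleophile than i-PrMgCl at this temperature, and the oxetane does not react.

Step 8
Reactants: 10 (10E)-16-bromohexadeca-1,10-dien-12-yne; 14 N-methoxy-N-methyl-3-[(2R)-oxetan-2-yl]propanamide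
Product: 16 (9E)-1-[(2R)-oxetan-2-yl]nonadeca-9,18-dien-7-yn-3-one, via enynyl Grignard reagent 15 (not isolated)
Conditions: Mg turnings, cat. 1,2-dibromoethane, THF, rt → 40 °C; then 14, THF, −20 → 0 °C; aq NH4Cl
Reagents that add atoms: none
Why: Weinreb ketone synthesis forms C6–C7; the chelated tetrahedral intermediate stops at mono-addition, cyclisation of the C7 centre onto the alkyne would need a four-membered ring, and oxetanes are not opened by Grignard reagents at or below 0 °C without an added Lewis acid.

Step 9
Reactants: 16 (9E)-1-[(2R)-oxetan-2-yl]nonadeca-9,18-dien-7-yn-3-one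
Product: 17 (9E)-3-hydroperoxy-3-methoxy-1-[(2R)-oxetan-2-yl]nonadeca-9,18-dien-7-yne (both epimers at C6)
Conditions: urea·H2O2 (10 equiv), CSA (10 mol %), MeOH, 0 °C; NaHCO3 quench
Reagents that add atoms: urea–hydrogen peroxide, NC(N)=O.OO; methanol, CO
Why: Acid-catalysed peroxyketalisation of a dialkyl ketone with anhydrous H2O2 in methanol through the oxocarbenium ion; alkenes and alkyne are inert to H2O2 here, the oxetane should persist under mild Brønsted acid at 0 °C, the C6 epimer mixture does not matter because C6 is equilibrated in step 10, and any material that already cyclises converges on 18.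

Step 10
Reactants: 17 (9E)-3-hydroperoxy-3-methoxy-1-[(2R)-oxetan-2-yl]nonadeca-9,18-dien-7-yne
Product: 18 2-[(3S,6R)-6-[(6E)-hexadeca-6,15-dien-4-yn-1-yl]-6-methoxy-1,2-dioxan-3-yl]ethan-1-ol
Conditions: Sc(OTf)3 (10 mol %), CH2Cl2/MeOH 20:1 (dilute), 0 °C → rt
Reagents that add atoms: none
Why: Intramolecular opening of a Lewis-acid-activated oxetane by a hydroperoxide (6-exo-tet, SN2) attacks C3 from the back, which inverts R to S and frees the C1 hydroxyl, attack at C1 being ruled out because it would need an eight-membered ring; C6 is set under thermodynamic control, since reversible ionisation of the peroxyketal in the presence of MeOH should funnel both epimers into the chair with axial OMe (anomeric effect) and both carbon chains equatorial, which is the 6R isomer with OMe cis to the C3 side chain.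

Step 11
Reactants: 18 2-[(3S,6R)-6-[(6E)-hexadeca-6,15-dien-4-yn-1-yl]-6-methoxy-1,2-dioxan-3-yl]ethan-1-ol
Product: 20 2-[(3S,6R)-6-[(6E)-hexadeca-6,15-dien-4-yn-1-yl]-6-methoxy-1,2-dioxan-3-yl]acetic acid (CNP0125368.1), via aldehyde 19 (not isolated)
Conditions: TEMPO (20 mol %), PhI(OAc)2 (2.2 equiv), MeCN/H2O 1:1, 0 °C → rt
Reagents that add atoms: water, O
Why: Oxoammonium-mediated oxidation of a primary alcohol through the aldehyde hydrate to the acid; the weakly acidic medium avoids base-induced β-elimination or Kornblum–DeLaMare cleavage of the β-peroxy aldehyde 19, and it leaves peroxide, alkenes, alkyne and both stereocentres untouched.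

## Compound list

1 | pyridazine | c1ccnnc1 | starting material
2 | pyridazine 1-oxide | [O-][n+]1ccccn1 | intermediate
3 | 9-bromonon-1-ene | C=CCCCCCCCBr | starting material
4 | non-8-en-1-ylmagnesium bromide | C=CCCCCCCC[Mg]Br | intermediate
5 | bromomagnesium 6-(non-8-en-1-yl)-1,6-dihydropyridazin-1-olate (racemic adduct) | C=CCCCCCCCC1C=CC=NN1O[Mg]Br | intermediate
6 | bromomagnesium (1Z,3E)-trideca-1,3,12-trien-1-yldiazotate | C=CCCCCCCC/C=C/C=C\N=NO[Mg]Br | intermediate
7 | (3E)-trideca-3,12-dien-1-yne | C=CCCCCCCC/C=C/C#C | intermediate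
8 | 1,3-dibromopropane | BrCCCBr | starting material
9 | lithium (3E)-trideca-3,12-dien-1-yn-1-ide | C=CCCCCCCC/C=C/C#C[Li] | intermediate
10 | (10E)-16-bromohexadeca-1,10-dien-12-yne | C=CCCCCCCC/C=C/C#CCCCBr | intermediate
11 | (R)-2-(but-3-en-1-yl)oxirane | C=CCC[C@@H]1CO1 | starting material
12 | (R)-2-(but-3-en-1-yl)oxetane | C=CCC[C@@H]1CCO1 | intermediate
13 | methyl 3-[(2R)-oxetan-2-yl]propanoate | COC(=O)CC[C@@H]1CCO1 | intermediate
14 | N-methoxy-N-methyl-3-[(2R)-oxetan-2-yl]propanamide | CON(C)C(=O)CC[C@@H]1CCO1 | intermediate
15 | [(6E)-hexadeca-6,15-dien-4-yn-1-yl]magnesium bromide | C=CCCCCCCC/C=C/C#CCCC[Mg]Br | intermediate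
16 | (9E)-1-[(2R)-oxetan-2-yl]nonadeca-9,18-dien-7-yn-3-one | C=CCCCCCCC/C=C/C#CCCCC(=O)CC[C@@H]1CCO1 | intermediate
17 | (9E)-3-hydroperoxy-3-methoxy-1-[(2R)-oxetan-2-yl]nonadeca-9,18-dien-7-yne (C6 epimers) | C=CCCCCCCC/C=C/C#CCCCC(OC)(OO)CC[C@@H]1CCO1 | intermediate
18 | 2-[(3S,6R)-6-[(6E)-hexadeca-6,15-dien-4-yn-1-yl]-6-methoxy-1,2-dioxan-3-yl]ethan-1-ol | C=CCCCCCCC/C=C/C#CCCC[C@]1(OC)CC[C@@H](CCO)OO1 | intermediate
19 | 2-[(3S,6R)-6-[(6E)-hexadeca-6,15-dien-4-yn-1-yl]-6-methoxy-1,2-dioxan-3-yl]acetaldehyde | C=CCCCCCCC/C=C/C#CCCC[C@]1(OC)CC[C@@H](CC=O)OO1 | intermediate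
20 | 2-[(3S,6R)-6-[(6E)-hexadeca-6,15-dien-4-yn-1-yl]-6-methoxy-1,2-dioxan-3-yl]acetic acid | C=CCCCCCCC/C=C/C#CCCC[C@]1(OC)CC[C@@H](CC(=O)O)OO1 | target

## Step count and risks

Total step count: 11.
Longest linear sequence: 7 steps (for example steps 1, 3, 4, 8, 9, 10, 11; the branches from 3 and from 11 are equally long).

**Risk 1, step 10.**
- What may go wrong: the 6-exo opening may be slower than intermolecular attack of methanol or of a second hydroperoxide on the activated oxetane. Partial ionisation at C3 may erode the inversion. The freed C1 hydroxyl may exchange with the C6 methoxy group.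
- Fallback, from 16 back to 18: the oxetane is replaced as electrophile by a secondary mesylate, which allows base-mediated intramolecular alkylation of the hydroperoxy ketal.
- MgBr2·OEt2 in Et2O should open the oxetane of 16 at the unhindered C1, with C3–O retained, to give bromohydrin ketone F1.
- MsCl/Et3N gives bromo mesylate ketone F2, and urea·H2O2 with Sc(OTf)3 in MeOH gives bromo mesylate hydroperoxy ketal F3.
- KOt-Bu/18-crown-6 in THF at 0 °C closes the ring by 6-exo displacement of the C3 mesylate with inversion. Attack on the primary bromide would need an eight-membered ring. CSA/MeOH then equilibrates C6, giving bromoethyl dioxane F4.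
- CsOAc in DMF gives acetate F5, and K2CO3/MeOH at 0 °C returns to 18.

**Risk 2, step 3.**
- What may go wrong: a second molecule of Grignard reagent may attack the ring-opened diazotate (double alkylation with loss of N2). The N-oxide may be deoxygenated. Incomplete outward rotation may erode the E geometry.
- Fallback, from 4 back to 7: the same C13–C14 bond is made by cross-coupling on a preformed E-haloenyne.
- Sonogashira coupling of (E)-1,2-dichloroethene (excess) with trimethylsilylacetylene (Pd(PPh3)4, CuI, n-BuNH2) gives chloroenyne F6.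
- Fe(acac)3-catalysed Kumada-type coupling of 4 with F6 (THF/NMP, 0 °C), with retention of geometry, gives silyl enyne F7.
- K2CO3/MeOH removes the silyl group and returns to 7.

**Risk 3, step 9.**
- What may go wrong: the equilibrium may stop short of full conversion. A second H2O2 may displace the methoxy group (gem-dihydroperoxide formation). The acid may start methanolysis of the oxetane.
- Fallback, from 16 back to 17: the ketone is first driven irreversibly to dimethyl ketal F8 with HC(OMe)3 and PPTS in MeOH.
- One methoxy group of F8 is then exchanged for OOH with anhydrous ethereal H2O2 and a trace of acid at 0 °C. Ionisation of a ketal needs much milder acid than activation of the ketone, and this returns to 17.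

## Further compounds

F1 | step 10 | bromohydrin ketone, (3R,12E)-1-bromo-3-hydroxydocosa-12,21-dien-10-yn-6-one | C=CCCCCCCC/C=C/C#CCCCC(=O)CC[C@@H](O)CCBr
F2 | step 10 | bromo mesylate ketone, (3R,12E)-1-bromo-6-oxodocosa-12,21-dien-10-yn-3-yl methanesulfonate | C=CCCCCCCC/C=C/C#CCCCC(=O)CC[C@@H](OS(C)(=O)=O)CCBr
F3 | step 10 | bromo mesylate hydroperoxy ketal, (3R,12E)-1-bromo-6-hydroperoxy-6-methoxydocosa-12,21-dien-10-yn-3-yl methanesulfonate (C6 epimers) | C=CCCCCCCC/C=C/C#CCCCC(OC)(OO)CC[C@@H](OS(C)(=O)=O)CCBr
F4 | step 10 | bromoethyl dioxane, (3S,6R)-3-(2-bromoethyl)-6-[(6E)-hexadeca-6,15-dien-4-yn-1-yl]-6-methoxy-1,2-dioxane | C=CCCCCCCC/C=C/C#CCCC[C@]1(OC)CC[C@@H](CCBr)OO1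
F5 | step 10 | acetate, 2-[(3S,6R)-6-[(6E)-hexadeca-6,15-dien-4-yn-1-yl]-6-methoxy-1,2-dioxan-3-yl]ethyl acetate | C=CCCCCCCC/C=C/C#CCCC[C@]1(OC)CC[C@@H](CCOC(C)=O)OO1
F6 | step 3 | chloroenyne, [(3E)-4-chlorobut-3-en-1-yn-1-yl]trimethylsilane | C[Si](C)(C)C#C/C=C/Cl
F7 | step 3 | silyl enyne, trimethyl[(3E)-trideca-3,12-dien-1-yn-1-yl]silane | C=CCCCCCCC/C=C/C#C[Si](C)(C)C
F8 | step 9 | dimethyl ketal, (9E)-3,3-dimethoxy-1-[(2R)-oxetan-2-yl]nonadeca-9,18-dien-7-yne | C=CCCCCCCC/C=C/C#CCCCC(OC)(OC)CC[C@@H]1CCO1
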